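**Retrosynthetic overview**
1. Ring letters: phenalenone = A (benzene ring carrying the five-membered ring), B (phenol ring), C (enone ring); D = cyclopentane, E = cyclopentenone, F = 1,3-dioxine, G/H = naphthalene. Enabling feature: the spiro ketal carbon of ring F is the β-carbon, and the D/E ring-fusion CH the α-carbon, of the ring E carbonyl, so ring F is a double Michael adduct of naphthalene-1,8-diol.
2. Ring F (last): conjugate transketalisation of the regiodefined β-methoxy dienone 14 with naphthalene-1,8-diol 3 (C–O exchange, then 6-exo-trig oxa-Michael closure), which also sets the ring-fusion CH.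
3. Ring D: Mukaiyama-type closure of the ring E silyloxydiene onto an ortho aryl acetal, then dehydrogenation, so that the leaving group sits only on the future ketal carbon (10 → 13 → 14).
4. Ring E and the carbinol centre: the aryllithium from bromide 5 adds anti to the silyloxy group of (R)-4-silyloxycyclopentenone 6; desilylation and oxidation erase the relay centre (5 → 10).
5. Rings A–C: [3+3] peri-annulation of 3 (C-4/C-5) with bromo-enaminone 2 gives 5. Order of ring closure: A, then D, then F (B, C, E, G and H come in with 3 and 6).

Key step: step 8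

Remark: the 9-hydroxyphenalenone unit is drawn throughout as the tautomer of the target SMILES (fast proton transfer between the two oxygens), and aryl addition in step 3 is assumed to occur anti to the silyloxy group, as is usual for 4-silyloxycyclopentenones.

**Step 1**
Reactants: 1 (E)-4-(dimethylamino)-1,1-dimethoxybut-3-en-2-one
Product: 2 (Z)-3-bromo-4-(dimethylamino)-1,1-dimethoxybut-3-en-2-one
Conditions: NBS (1.05 equiv), CH2Cl2, 0 °C
Reagents that add atoms: N-bromosuccinimide, O=C1CCC(=O)N1Br
Why: Electrophilic α-bromination of a push–pull enaminone (enamine-type halogenation) should occur only at the nucleophilic α-carbon; no stereocentre is formed.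

**Step 2**
Reactants: 2 (Z)-3-bromo-4-(dimethylamino)-1,1-dimethoxybut-3-en-2-one; 3 naphthalene-1,8-diol
Product: 5 5-bromo-6-(dimethoxymethyl)-9-hydroxy-1H-phenalen-1-one, via C-alkenylated naphthalenediol 4 (not isolated)
Conditions: CF3CO2H (3 equiv), 3 Å MS, (CF3)2CHOH/CH2Cl2 1:4, 0 °C to rt, Ar
Reagents that add atoms: none
Why: Proposed new method: acid turns the bromo-enaminone into a vinylogous iminium ion, C-4 of the diol (para to OH) adds to the aminomethylene carbon with loss of dimethylamine to give 4, the peri carbon C-5 (para to the second OH) then attacks the ketone in a six-membered cyclodehydration and tautomerisation gives the 9-hydroxyphenalenone; the closest known reaction types are the peri-annulation of naphthols with three-carbon 1,3-dielectrophiles (perinaphthenone synthesis) and Bradsher cyclodehydration, the symmetry of 3 makes both orientations identical, and the sieves take up the water so that the acetal should survive.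

**Step 3**
Reactants: 5 5-bromo-6-(dimethoxymethyl)-9-hydroxy-1H-phenalen-1-one; 6 (R)-4-[(tert-butyldimethylsilyl)oxy]cyclopent-2-en-1-one
Product: 8 5-[(1S,4R)-4-[(tert-butyldimethylsilyl)oxy]-1-hydroxycyclopent-2-en-1-yl]-6-(dimethoxymethyl)-9-hydroxy-1H-phenalen-1-one, via dilithio phenalenonate 7 (not isolated)
Conditions: n-BuLi (2.05 equiv), THF, −78 °C; then 6, LaCl3·2LiCl (1.1 equiv), −78 °C; AcOH (2.1 equiv), −78 °C to rt
Reagents that add atoms: none
Why: The first equivalent of base converts the vinylogous acid into its lithium salt (in situ protection of the phenalenone carbonyl), the second effects bromine–lithium exchange, and the LaCl3-promoted 1,2-addition of the aryllithium to the enone should occur on the face anti to the silyloxy group (1,3-substrate control), which sets the carbinol centre.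

**Step 4**
Reactants: 8 silyl ether adduct from step 3
Product: 9 (1S,4R)-1-[6-(dimethoxymethyl)-9-hydroxy-1-oxo-1H-phenalen-5-yl]cyclopent-2-ene-1,4-diol
Conditions: TBAF (1.5 equiv), AcOH (1.5 equiv), THF, 0 °C to rt
Reagents that add atoms: none
Why: Buffered fluoride desilylation should cleave the secondary silyl ether without ionising the acid-sensitive tertiary allylic benzylic alcohol or touching the acetal; no stereocentre is affected.

**Step 5**
Reactants: 9 cis-1,4-diol from step 4
Product: 10 (4S)-4-[6-(dimethoxymethyl)-9-hydroxy-1-oxo-1H-phenalen-5-yl]-4-hydroxycyclopent-2-en-1-one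
Conditions: MnO2 (15 equiv), CH2Cl2, rt
Reagents that add atoms: none
Why: Chemoselective MnO2 oxidation of the secondary allylic alcohol gives the enone, the tertiary alcohol cannot be oxidised, and the relay stereocentre from 6 is erased, leaving the carbinol centre as the only stereocentre.

**Step 6**
Reactants: 10 hydroxy enone acetal from step 5
Product: 13 pentacyclic β-methoxy ketone (rings A–E; cis-fused; carbinol carbon R; ring-fusion CH S; both epimers at the methoxy carbon), via tris-silylated silyloxydiene 11 (not isolated), via bis-silylated cyclised ketone 12 (not isolated)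
Conditions: TMSOTf (4.5 equiv), Et3N (3.5 equiv), CH2Cl2, −78 to −20 °C; then citric acid, MeOH/H2O, 0 °C
Reagents that add atoms: none
Why: Silylation of both hydroxyls and soft enolisation give the 2-silyloxydiene 11, whose α′-carbon adds to the acetal-derived oxocarbenium ion in an intramolecular Mukaiyama-type reaction (5-exo-trig, enol-exo closure of ring D); the two five-membered rings can only fuse cis, so the ring-fusion CH follows the carbinol centre, and the methoxy-bearing centre is of no consequence because step 7 removes it.

**Step 7**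
Reactants: 13 pentacyclic β-methoxy ketone
Product: 14 pentacyclic β-methoxy dienone (vinylogous methyl ester; ring D alkene between the methoxy carbon and the ring-fusion carbon; carbinol carbon S by CIP with unchanged spatial arrangement)
Conditions: IBX (1.5 equiv), 4-methoxypyridine N-oxide (1.5 equiv), DMSO, 25 °C
Reagents that add atoms: none
Why: IBX dehydrogenation of a ketone to an enone proceeds through the enol; the only enolisable α-hydrogen is the ring-fusion CH and the only β-hydrogen sits on the methoxy carbon, so both epimers of 13 should converge on the one regiodefined vinylogous ester.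

**Step 8**
Reactants: 14 pentacyclic β-methoxy dienone; 3 naphthalene-1,8-diol
Product: 16 spiropreussione B, via aryloxy dienone 15 (not isolated)
Conditions: 3 (1.5 equiv), camphor-10-sulfonic acid (0.2 equiv), 5 Å MS, ClCH2CH2Cl, 50 °C, Ar
Reagents that add atoms: none
Why: Acid-catalysed conjugate transketalisation: protonation of the cross-conjugated vinylogous ester lets one naphthol oxygen add to the β-carbon and methanol leaves (addition–elimination to 15), then the peri hydroxyl closes the 1,3-dioxine ring F by a 6-exo-trig oxa-Michael addition and the enol tautomerises to the ketone. The closest known reaction types are the acid-catalysed conversion of β-alkoxy enones (masked 1,3-dicarbonyls) into cyclic β-keto acetals with diols and the ketalisation of ketones with naphthalene-1,8-diol. The new ring-fusion stereocentre is set in the final C-protonation, which must occur on the face of the hydroxyl group because the two five-membered rings can only be cis-fused, so the existing carbinol centre controls it. Regioselectivity (ketal at the benzylic β-carbon, not at the enone carbonyl carbon) is secured because the leaving group sits only on that carbon and no free 1,3-diketone or oxocarbenium ion next to the electron-poor phenalenone is involved; addition of the naphthol to the other enone β-carbon is reversible and unproductive, and C-alkylation of the diol (as used in step 2 at a CH carbon) is disfavoured here because the electrophilic carbon is fully substituted. Relief of the strain of the ring-fusion alkene and uptake of methanol by the sieves should drive the equilibrium to the spiroketal.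

**Compound list**
1 | (E)-4-(dimethylamino)-1,1-dimethoxybut-3-en-2-one | COC(OC)C(=O)/C=C/N(C)C | starting material
2 | (Z)-3-bromo-4-(dimethylamino)-1,1-dimethoxybut-3-en-2-one | COC(OC)C(=O)/C(Br)=C/N(C)C | intermediate
3 | naphthalene-1,8-diol | Oc1cccc2cccc(O)c12 | starting material
4 | (E)-3-bromo-4-(4,5-dihydroxynaphthalen-1-yl)-1,1-dimethoxybut-3-en-2-one (not isolated) | COC(OC)C(=O)/C(Br)=C\c1ccc(O)c2c(O)cccc12 | intermediate
5 | 5-bromo-6-(dimethoxymethyl)-9-hydroxy-1H-phenalen-1-one | O=C1C=Cc2cc(Br)c(C(OC)OC)c3ccc(O)c1c23 | intermediate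
6 | (R)-4-[(tert-butyldimethylsilyl)oxy]cyclopent-2-en-1-one | O=C1C=C[C@H](O[Si](C)(C)C(C)(C)C)C1 | starting material
7 | lithium 5-lithio-6-(dimethoxymethyl)-1-oxo-1H-phenalen-9-olate (not isolated) | O=C1C=Cc2cc([Li])c(C(OC)OC)c3ccc(O[Li])c1c23 | intermediate
8 | 5-[(1S,4R)-4-[(tert-butyldimethylsilyl)oxy]-1-hydroxycyclopent-2-en-1-yl]-6-(dimethoxymethyl)-9-hydroxy-1H-phenalen-1-one (OH and OSi cis) | O=C1C=Cc2cc([C@@]4(O)C=C[C@H](O[Si](C)(C)C(C)(C)C)C4)c(C(OC)OC)c3ccc(O)c1c23 | intermediate
9 | (1S,4R)-1-[6-(dimethoxymethyl)-9-hydroxy-1-oxo-1H-phenalen-5-yl]cyclopent-2-ene-1,4-diol | O=C1C=Cc2cc([C@@]4(O)C=C[C@H](O)C4)c(C(OC)OC)c3ccc(O)c1c23 | intermediate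
10 | (4S)-4-[6-(dimethoxymethyl)-9-hydroxy-1-oxo-1H-phenalen-5-yl]-4-hydroxycyclopent-2-en-1-one | O=C1C=Cc2cc([C@@]4(O)C=CC(=O)C4)c(C(OC)OC)c3ccc(O)c1c23 | intermediate
11 | 5-[(1R)-1,4-bis(trimethylsilyloxy)cyclopenta-2,4-dien-1-yl]-6-(dimethoxymethyl)-9-(trimethylsilyloxy)-1H-phenalen-1-one (not isolated) | O=C1C=Cc2cc([C@@]4(O[Si](C)(C)C)C=CC(O[Si](C)(C)C)=C4)c(C(OC)OC)c3ccc(O[Si](C)(C)C)c1c23 | intermediate
12 | bis(trimethylsilyl) ether of 13 (silyl on the tertiary and the phenalenone oxygen; carbinol carbon R, ring-fusion CH S, both methoxy epimers; not isolated) | O=C1C=Cc2cc3c(c4ccc(O[Si](C)(C)C)c1c24)C(OC)[C@@H]1C(=O)C=C[C@]31O[Si](C)(C)C | intermediate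
13 | pentacyclic β-methoxy ketone: 9-hydroxyphenalenone carrying on C-5/C-6 a cis-fused bicyclo[3.3.0]octenone; ring D = C-6–CH(OMe)–CH–C(OH)–C-5, ring E = CH–C(=O)–CH=CH–C(OH); carbinol carbon R, ring-fusion CH S, both methoxy epimers | O=C1C=Cc2cc3c(c4ccc(O)c1c24)C(OC)[C@@H]1C(=O)C=C[C@]31O | intermediate
14 | pentacyclic β-methoxy dienone: as 13 but with a C=C between the methoxy carbon and the ring-fusion carbon (vinylogous methyl ester); carbinol carbon S | O=C1C=Cc2cc3c(c4ccc(O)c1c24)C(OC)=C1C(=O)C=C[C@]31O | intermediate
15 | as 14 with 8-hydroxynaphthalen-1-yloxy in place of methoxy (not isolated); carbinol carbon S | O=C1C=Cc2cc3c(c4ccc(O)c1c24)C(Oc1cccc2cccc(O)c12)=C1C(=O)C=C[C@]31O | intermediate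
16 | spiropreussione B (carbinol ring-fusion carbon R, ring-fusion CH S, cis-fused) | O=C1C=Cc2cc3c(c4ccc(O)c1c24)C1(Oc2cccc4cccc(c24)O1)[C@@H]1C(=O)C=C[C@]31O | target

**Step count and risks**
Total step count: 8. Longest linear sequence: 8 steps (from 1).

Steps most likely to fail:

1. Step 2 (Proposed new method). The diol may react through C-2 and oxygen instead of C-4 and C-5, giving naphthopyran or pyrylium-type products; it may also oligomerise oxidatively, and the water formed may cleave the acetal. Fallback, setting out from 3 and returning at 5: both hydroxyls would be methylated (MeI, K2CO3, acetone) to 1,8-dimethoxynaphthalene F1. Vilsmeier–Haack formylation (POCl3, DMF) para to a methoxy group would give 4,5-dimethoxynaphthalene-1-carbaldehyde F2. Horner–Wadsworth–Emmons olefination with dimethyl (1-bromo-3,3-dimethoxy-2-oxopropyl)phosphonate (LiCl, DBU, MeCN) would give 3-bromo-4-(4,5-dimethoxynaphthalen-1-yl)-1,1-dimethoxybut-3-en-2-one F3, in which the first C–C bond is already fixed at the right carbon. Bradsher-type cyclodehydration onto the peri position (CH3SO3H, HC(OMe)3, CH2Cl2) would give 5-bromo-6-(dimethoxymethyl)-1,9-dimethoxyphenalenium methanesulfonate F4, and aqueous LiOH would cleave both vinylogous methyl ester groups to give 5.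

2. Step 3. Halogen–metal exchange may be incomplete or the aryllithium quenched because the dianion is poorly soluble; the organolithium may add to the phenalenonate; enone 6 may enolise and lose silanol; facial selectivity may be poor. Fallback, setting out from 5 and returning at 10: Suzuki–Miyaura coupling of 5 with 4,4,5,5-tetramethyl-2-(5-methylfuran-2-yl)-1,3,2-dioxaborolane (Pd(PPh3)4, K2CO3, dioxane/H2O) would give 6-(dimethoxymethyl)-9-hydroxy-5-(5-methylfuran-2-yl)-1H-phenalen-1-one F5. Oxidative opening of the furan (mCPBA, CH2Cl2, 0 °C) would give (Z)-1-[6-(dimethoxymethyl)-9-hydroxy-1-oxo-1H-phenalen-5-yl]hex-2-ene-1,4-dione F6. Intramolecular aldol addition of the methyl ketone to the aryl ketone (Et3N, CH2Cl2) would give the racemic hydroxy enone F7. Separation on a chiral stationary phase would give 10 and leave its (R)-enantiomer F8; the carbinol centre would then come from resolution instead of from the chiral pool.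

3. Step 8. Exchange at the hindered β-carbon may be slow or incomplete, the diol may be C-alkylated, the oxa-Michael closure may revert, and prolonged acid may erode the carbinol configuration by retro-aldol opening. Fallback, setting out from 14 and returning at 16: 14 would be converted with thiophenol (cat. camphor-10-sulfonic acid, CH2Cl2) into the vinylogous thioester, the phenylthio dienone F9. The monosodium salt of 3 (NaH 1 equiv, DMF, 0 °C) would then displace thiolate in an anionic addition–elimination, and buffered acidification (AcOH) would close the dioxine ring to 16.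

**Further compounds**
F1 | step 2 | 1,8-dimethoxynaphthalene | COc1cccc2cccc(OC)c12
F2 | step 2 | 4,5-dimethoxynaphthalene-1-carbaldehyde | COc1ccc(C=O)c2cccc(OC)c12
F3 | step 2 | 3-bromo-4-(4,5-dimethoxynaphthalen-1-yl)-1,1-dimethoxybut-3-en-2-one (E/Z mixture) | COC(OC)C(=O)C(Br)=Cc1ccc(OC)c2c(OC)cccc12
F4 | step 2 | 5-bromo-6-(dimethoxymethyl)-1,9-dimethoxyphenalenium methanesulfonate | C[O+]=C1C=Cc2cc(Br)c(C(OC)OC)c3ccc(OC)c1c23.CS(=O)(=O)[O-]
F5 | step 3 | 6-(dimethoxymethyl)-9-hydroxy-5-(5-methylfuran-2-yl)-1H-phenalen-1-one | O=C1C=Cc2cc(-c4ccc(C)o4)c(C(OC)OC)c3ccc(O)c1c23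
F6 | step 3 | (Z)-1-[6-(dimethoxymethyl)-9-hydroxy-1-oxo-1H-phenalen-5-yl]hex-2-ene-1,4-dione | O=C1C=Cc2cc(C(=O)/C=C\C(C)=O)c(C(OC)OC)c3ccc(O)c1c23
F7 | step 3 | racemic 4-[6-(dimethoxymethyl)-9-hydroxy-1-oxo-1H-phenalen-5-yl]-4-hydroxycyclopent-2-en-1-one | O=C1C=Cc2cc(C4(O)C=CC(=O)C4)c(C(OC)OC)c3ccc(O)c1c23
F8 | step 3 | (4R)-4-[6-(dimethoxymethyl)-9-hydroxy-1-oxo-1H-phenalen-5-yl]-4-hydroxycyclopent-2-en-1-one | O=C1C=Cc2cc([C@]4(O)C=CC(=O)C4)c(C(OC)OC)c3ccc(O)c1c23
F9 | step 8 | phenylthio dienone (as 14 with phenylsulfanyl in place of methoxy) | O=C1C=Cc2cc3c(c4ccc(O)c1c24)C(Sc1ccccc1)=C1C(=O)C=C[C@]31O
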